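The rate constants are invented, and the outcome is calculated.

The easy step comes first: free catalyst stands on the left of both substrate capture and isomerisation, so those two rates can be divided.

    free catalyst + added ligand ⇌ idle complex (K1 = 440 M⁻¹, k1 = 0.0028 M⁻¹ s⁻¹)
    substrate + free catalyst → catalyst intermediate A (k2 = 1.3 M⁻¹ s⁻¹)
    precatalyst → free catalyst (k3 = 2.1 × 10⁻⁶ s⁻¹)
    coupling partner + catalyst intermediate A → catalyst intermediate B (k4 = 0.086 M⁻¹ s⁻¹)
    catalyst intermediate B → free catalyst + target (k5 = 0.0017 s⁻¹)
    target + free catalyst ⇌ isomer of the product + free catalyst, rate k6*[free catalyst]*[target] forward; the back reaction follows from the equilibrium constant (K6 = 0.58, k6 = 0.025 M⁻¹ s⁻¹)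

the same everywhere: substrate 0.024 M; coupling partner 1.00 equiv; added ligand 2.3 mM; time 3.0 d

|  | precatalyst |
|---|---|
| north-east | 0.5 mol% |
| east | 1 mol% |
| south-west | 2 mol% |
| south-east | 4 mol% |
| west | 8 mol% |

- amount of target at the end, in percent of the substrate charged for north-east, east, south-west, south-east, west, in this order
- the course of these numbers from the first flask to the last (falls all the way / hardly changes / rises, then falls / rises all the way / falls, then rises)

- "hardly changes" means that all values lie within two and a half points (for a concentration: within two and a half percent of the largest)
- run time (north-east): 3.0 d

Free catalyst captures substrate at 1.3 M⁻¹ s⁻¹ times the product of the two concentrations, and it turns target into isomer of the product at 0.025 M⁻¹ s⁻¹ times the product of its own concentration and that of target. In the ratio of these forward rates, free catalyst and time drop out. What remains is a constant times target over substrate. That constant, 0.0192, is the selectivity factor: the number of target molecules isomerised per substrate molecule captured when target and substrate stand equal.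

Summing this ratio along the conversion, with target counted as the substrate consumed and with the back reaction and the material held in the two catalyst intermediates neglected, gives an estimate of the isomer at any fraction of substrate left. At a fraction of 0.5 it is 0.371 % of the charge. The two forward rates come nearly level when the fraction of substrate left has fallen to the factor itself. There the isomer is 5.71 % of the charge, and target peaks near 92.4 %. Beyond that point target falls, towards its equilibrium share of 63.3 %.

One number is not enough, however, since the factor contains no loading. In the north-east flask the half-life of the precatalyst by its activation step alone, 3.8 d, is longer than the run of 3.0 d, so precatalyst goes on releasing free catalyst during the run. Placing each flask on this curve takes a count of turnovers, and the hand reckoning stops here, with a peak and an equilibrium share but no row.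

The forecast goes further, with 24.3 %, 44.7 %, 73.4 %, 91 % and 69 %, course rises, then falls; of the last flask it says: “Free catalyst then accumulates”.

The simulation gives 24.7 %, 45.4 %, 74.0 %, 91.4 % and 67.3 %, course rises, then falls.

In the south-east flask at the end, 91.4 % of target faces 2.00 % of substrate, which puts forward isomerisation at 0.877 of the rate of substrate capture, and the turn of the row is read at 4.1 mol%, beside that flask's 4 mol%. In the south-west flask at the end, 74.0 % of target faces 23.9 % of substrate, the same division gives 0.0594, and the isomer stands at 1.24 %, against 5.11 % in the south-east flask.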